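**Plan**

Numbering: ring A is the 11-membered ring N4–C5–C6–C7–C8–C9(=O)–C10(Et)–C11–C12–C1–C9a(=O); ring B is the γ-lactam N4/C9a/C1/C2/C3; ring C is the γ-lactone C11(O)–C12–C13(Me)–C14(=O); ring D is the γ-lactone C18(O)–C19–C20(Me)–C21(=O) on C3.
Cuts: C8–C9 first (ring A opens to a C9 S-(2-pyridyl) thioester and a C8 primary iodide), then C10–C11 (aldol, ring C reopened at O–C14), C18–C19 and C18–H (ring D), C1–C12 together with C13–CH3 (Michael addition/alkylation), and N4–C5.
Forward: ring B is bought and N-alkylated; a one-pot Michael addition/methylation onto a chiral 5-alkoxybutenolide attaches C12–C14; ring D follows by zinc-homoenolate acylation and ketone reduction; the butenolide acetal is opened to the C11 aldehyde; an aldol adds C9/C10 and ring C closes; ring A is closed last.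
Stereochemistry: C3 from the chiral pool; C1 trans to the C3 substituent; C12 and C13 relayed from the menthyloxy acetal carbon, which is then sacrificed; C20 from the zinc reagent; C18 by Felkin–Anh reduction; C10 and C11 from the oxazolidinone auxiliary.
Feature that allows the key event: C9 and N4 are joined only by the unbranched chain C5–C8, so the cut leaves an acyl electrophile and a plain primary iodide; the cis-substituted ring C (C11, C12) and the planar lactam of ring B hold both arms on one face, and the ketone is formed base-free at its final oxidation level next to the α-branched, β-acyloxy C10.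

Key step: step 14

Assumption: butenolide 6 and the THF solution of zinc reagent 13 are taken as purchasable, and the menthyl acylal is assumed to survive brief CrO3/H2SO4 at 0 °C.

**Route**

Step 1
Reactants: 1 (S)-5-(hydroxymethyl)pyrrolidin-2-one
Product: 2 (S)-5-[(tert-butyldimethylsilyloxy)methyl]pyrrolidin-2-one
Conditions: TBSCl, imidazole, DMF, 0 → 23 °C
Reagents that add atoms: tert-butyldimethylsilyl chloride, CC(C)(C)[Si](C)(C)Cl
Why: Imidazole-promoted O-silylation of the primary alcohol is much faster than reaction at the lactam N–H and masks the hydroxyl (the future C18) for the base steps that follow.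

Step 2
Reactants: 2 (S)-5-[(tert-butyldimethylsilyloxy)methyl]pyrrolidin-2-one; 3 1-bromo-4-chlorobutane
Product: 5 (S)-1-(4-chlorobutyl)-5-[(tert-butyldimethylsilyloxy)methyl]pyrrolidin-2-one, via sodium lactamate 4 (not isolated)
Conditions: NaH, DMF, 0 °C; then 3, 0 → 23 °C
Reagents that add atoms: sodium hydride, [Na+].[H-] (sodium of 4 only)
Why: Lactam N-alkylation (SN2) takes place at the C–Br end of 3 because bromide is displaced far faster than chloride, which leaves the C8 chloride as a latent iodide.

Step 3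
Reactants: 5 (S)-1-(4-chlorobutyl)-5-[(tert-butyldimethylsilyloxy)methyl]pyrrolidin-2-one; 6 (5S)-5-[(1S,2R,5S)-menthyloxy]furan-2(5H)-one
Product: 9 silyl ether acylal (3S,5S)-1-(4-chlorobutyl)-3-[(2S,3S,4S)-2-[(1S,2R,5S)-menthyloxy]-4-methyl-5-oxotetrahydrofuran-3-yl]-5-[(tert-butyldimethylsilyloxy)methyl]pyrrolidin-2-one, via lactam lithium enolate 7 (not isolated), via lithium enolate of the Michael adduct 8 (not isolated)
Conditions: LiN(i-Pr)2, THF, −78 °C; 6, −78 °C; then MeI, DMPU, −78 → −30 °C
Reagents that add atoms: iodomethane, CI; lithium diisopropylamide, [Li]N(C(C)C)C(C)C (lithium of 7 and 8 only)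
Why: Tandem Michael addition–enolate alkylation: the lactam enolate attacks C12 of the butenolide on the face opposite the menthyloxy group and through its own face opposite the C3 side chain (C12 S, C1 S, 1,3-trans on ring B), and the lactone enolate so formed is methylated anti to the new C12 substituent (C13 S).

Step 4
Reactants: 9 silyl ether acylal
Product: 12 carboxylic acid (2S,4S)-1-(4-chlorobutyl)-4-[(2S,3S,4S)-2-[(1S,2R,5S)-menthyloxy]-4-methyl-5-oxotetrahydrofuran-3-yl]-5-oxopyrrolidine-2-carboxylic acid, via primary alcohol 10 (not isolated), via aldehyde 11 (not isolated)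
Conditions: CrO3, H2SO4, H2O, acetone, 0 °C
Reagents that add atoms: water, O
Why: Jones oxidation: the aqueous acid removes the primary silyl ether and hexavalent chromium takes the alcohol through the aldehyde hydrate to the acid, while the acylal, the lactam and the alkyl chloride are expected to be inert at 0 °C.

Step 5
Reactants: 12 carboxylic acid; 13 (R)-(3-methoxy-2-methyl-3-oxopropyl)zinc bromide
Product: 15 γ-keto ester, methyl (2S)-4-[(2S,4S)-1-(4-chlorobutyl)-4-(menthyloxy lactone)-5-oxopyrrolidin-2-yl]-2-methyl-4-oxobutanoate, via acid chloride 14 (not isolated)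
Conditions: (COCl)2, DMF (cat.), CH2Cl2, 0 → 23 °C; concentrate; then 13, Pd(PPh3)4 (5 mol %), THF, 0 → 23 °C
Reagents that add atoms: oxalyl chloride, O=C(Cl)C(Cl)=O (chlorine of 14 only)
Why: Acid chloride formation followed by palladium-catalysed acylation of a zinc homoenolate (Negishi-type ketone synthesis) joins C18 to C19 under neutral conditions, brings in C20 with its configuration fixed in the reagent (R in 13 becomes S at C20 by priority change only), and the tertiary lactam nitrogen rules out oxazolone racemisation at C3.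

Step 6
Reactants: 15 γ-keto ester
Product: 17 bis-lactone acylal (ring D closed as (2S,4S)-4-methyl-5-oxotetrahydrofuran-2-yl on C3, menthyl acylal kept), via hydroxy ester 16 (not isolated)
Conditions: LiBH(s-Bu)3, THF, −78 °C; AcOH quench; then TsOH·H2O (cat.), CH2Cl2, 23 °C
Reagents that add atoms: none
Why: Felkin–Anh reduction by the bulky, non-chelating hydride (N4 anti to the incoming hydride, attack past H3) should give the syn amino alcohol, C18 S, which closes ring D onto the methyl ester (lactonisation), while lactone and acylal carbonyls are not reduced at −78 °C.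

Step 7
Reactants: 17 bis-lactone acylal
Product: 18 lactol (pseudo-acid; as 17 with OH in place of menthyloxy at C11, both C11 epimers, in equilibrium with the open aldehyde acid)
Conditions: 3 M HCl, 1,4-dioxane, 50 °C
Reagents that add atoms: water, O
Why: Acid-catalysed hydrolysis of the mixed acylal (through the acyloxocarbenium ion) frees the stereocontrolling menthol and leaves C11 at the aldehyde oxidation level as its lactol, rings B and D being stable to aqueous acid.

Step 8
Reactants: 18 lactol
Product: 19 aldehyde ester, methyl (2S,3S)-3-[(3S,5S)-1-(4-chlorobutyl)-5-[(2S,4S)-4-methyl-5-oxotetrahydrofuran-2-yl]-2-oxopyrrolidin-3-yl]-2-methyl-4-oxobutanoate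
Conditions: Me3SiCHN2, PhMe/MeOH, 0 °C
Reagents that add atoms: (trimethylsilyl)diazomethane, C[Si](C)(C)C=[N+]=[N-]
Why: Esterification with the diazoalkane traps the open-chain carboxylic acid tautomer of the ring–chain equilibrium as the methyl ester and so uncovers the free C11 aldehyde without acid or base that could epimerise C12.

Step 9
Reactants: 20 (S)-4-benzyloxazolidin-2-one; 21 butanoyl chloride
Product: 23 (S)-4-benzyl-3-butanoyloxazolidin-2-one, via N-lithio oxazolidinone 22 (not isolated)
Conditions: n-BuLi, THF, −78 °C; then 21, −78 → 0 °C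
Reagents that add atoms: n-butyllithium, [Li]CCCC (lithium of 22 only)
Why: N-Acylation of the lithiated oxazolidinone with the acid chloride is the standard loading of the auxiliary.

Step 10
Reactants: 19 aldehyde ester; 23 (S)-4-benzyl-3-butanoyloxazolidin-2-one
Product: 26 imide lactone (rings B, C and D complete; C9 as N-acyl oxazolidinone; C10 S, C11 R), via boron enolate 24 (not isolated), via syn-aldol adduct 25 (not isolated)
Conditions: 23, Bu2BOTf, i-Pr2NEt, CH2Cl2, 0 °C; 19, −78 → 0 °C; pH 7 buffer, MeOH, H2O2; then PPTS, PhMe, 60 °C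
Reagents that add atoms: dibutylboron triflate, CCCCB(CCCC)OS(=O)(=O)C(F)(F)F (boron and butyl groups of 24 only)
Why: Evans syn-aldol: the Z-boron enolate reacts through a Zimmerman–Traxler chair on the face away from the benzyl group so that reagent control sets C10 S and C11 R, and mild acid then lactonises the new C11 hydroxyl onto the C14 ester to close ring C with C10 and C1 cis.

Step 11
Reactants: 26 imide lactone
Product: 28 chloro acid (C9 = CO2H), via peroxy acid 27 (not isolated)
Conditions: LiOH, H2O2, THF/H2O, 0 °C; Na2SO3; then 1 M HCl to pH 2, 23 °C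
Reagents that add atoms: hydrogen peroxide, OO
Why: Hydroperoxide cleavage of the N-acyloxazolidinone: the α-effect nucleophile attacks the exocyclic carbonyl selectively, sulfite reduces the peroxy acid, and any lactone opened by hydroxide should reclose on acidification.

Step 12
Reactants: 28 chloro acid
Product: 29 iodo acid
Conditions: NaI, acetone, reflux
Reagents that add atoms: sodium iodide, [Na+].[I-]
Why: Finkelstein exchange (SN2, driven by precipitation of NaCl) turns the robust chloride carried through the route into the iodide needed for halogen abstraction by nickel.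

Step 13
Reactants: 29 iodo acid
Product: 30 S-(pyridin-2-yl) thioester of 29
Conditions: 2,2′-dipyridyl disulfide, PPh3, CH2Cl2, 23 °C
Reagents that add atoms: 2,2′-dipyridyl disulfide, c1ccc(SSc2ccccn2)nc1
Why: Redox condensation (phosphine/disulfide thioesterification) activates only the free C9 acid under neutral conditions at room temperature, so C10 should not epimerise.

Step 14
Reactants: 30 S-(pyridin-2-yl) thioester
Product: 31 target, (C1S,C3S,C10S,C11R,C12S,C13S,C18S,C20S)-keto lactam with rings A–D
Conditions: NiBr2(dme) (0.5 equiv), 4,4′-di-tert-butyl-2,2′-bipyridine (0.5 equiv), Zn dust (10 equiv), degassed DMA, 23 °C; 30 added by syringe pump over 12 h (final 2 mM)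
Reagents that add atoms: none
Why: Proposed new method: an intramolecular nickel-catalysed reductive acyl–alkyl cross-electrophile coupling, whose closest known reaction type is the intermolecular nickel/bipyridine/zinc ketone synthesis from S-(2-pyridyl) thioesters and primary alkyl iodides, a coupling that tolerates esters, amides and α-stereocentres. Zerovalent nickel inserts into the C9–S bond (N,S-chelation by the 2-pyridyl group makes this the only acyl C–X bond that reacts, so both γ-lactones and the lactam stay inert), a monovalent nickel species abstracts iodine from C8, and the primary C8 radical is captured by the acyl–nickel centre of its own molecule to give a trivalent acyl(alkyl)nickel that reductively eliminates the C8–C9 bond. The one ring closed is the eleven-membered ring A, formed end to end by radical capture at nickel followed by C(sp2)–C(sp3) reductive elimination, and no new stereocentre arises. The closure is helped by the cis-3,4-disubstituted ring C (C11/C12) and the planar lactam N4–C9a(=O) of ring B, which hold the acyl arm and the N-butyl arm on one face. The step needs ring closure to win over intermolecular coupling and reduction of the C–I bond, which slow addition into a dilute, nickel-rich mixture should secure, and it needs C10 to stay intact beside the new ketone and its β-acyloxy group, which the neutral, base-free conditions at room temperature should secure because neither enolisation, decarbonylation nor β-elimination is expected there.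

**Compound list**

1 | (S)-5-(hydroxymethyl)pyrrolidin-2-one | O=C1CC[C@@H](CO)N1 | starting material
2 | (S)-5-[(tert-butyldimethylsilyloxy)methyl]pyrrolidin-2-one | O=C1CC[C@@H](CO[Si](C)(C)C(C)(C)C)N1 | intermediate
3 | 1-bromo-4-chlorobutane | ClCCCCBr | starting material
4 | sodium lactamate of 2 | [Na+].O=C1CC[C@@H](CO[Si](C)(C)C(C)(C)C)[N-]1 | intermediate
5 | (S)-1-(4-chlorobutyl)-5-[(tert-butyldimethylsilyloxy)methyl]pyrrolidin-2-one | ClCCCCN1C(=O)CC[C@H]1CO[Si](C)(C)C(C)(C)C | intermediate
6 | (5S)-5-[(1S,2R,5S)-menthyloxy]furan-2(5H)-one | O=C1C=C[C@@H](O[C@H]2C[C@@H](C)CC[C@@H]2C(C)C)O1 | starting material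
7 | lithium enolate of 5 | [Li]OC1=CC[C@@H](CO[Si](C)(C)C(C)(C)C)N1CCCCCl | intermediate
8 | lithium enolate of the Michael adduct (ring-C lactone enolate) | ClCCCCN1C(=O)[C@@H](C[C@H]1CO[Si](C)(C)C(C)(C)C)[C@@H]1[C@@H](O[C@H]2C[C@@H](C)CC[C@@H]2C(C)C)OC(O[Li])=C1 | intermediate
9 | silyl ether acylal, (3S,5S)-1-(4-chlorobutyl)-3-[(2S,3S,4S)-2-[(1S,2R,5S)-menthyloxy]-4-methyl-5-oxotetrahydrofuran-3-yl]-5-[(tert-butyldimethylsilyloxy)methyl]pyrrolidin-2-one | ClCCCCN1C(=O)[C@@H](C[C@H]1CO[Si](C)(C)C(C)(C)C)[C@@H]1[C@@H](O[C@H]2C[C@@H](C)CC[C@@H]2C(C)C)OC(=O)[C@H]1C | intermediate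
10 | primary alcohol from 9 (C18 OH) | ClCCCCN1C(=O)[C@@H](C[C@H]1CO)[C@@H]1[C@@H](O[C@H]2C[C@@H](C)CC[C@@H]2C(C)C)OC(=O)[C@H]1C | intermediate
11 | C18 aldehyde from 10 | ClCCCCN1C(=O)[C@@H](C[C@H]1C=O)[C@@H]1[C@@H](O[C@H]2C[C@@H](C)CC[C@@H]2C(C)C)OC(=O)[C@H]1C | intermediate
12 | carboxylic acid, (2S,4S)-1-(4-chlorobutyl)-4-[(2S,3S,4S)-2-[(1S,2R,5S)-menthyloxy]-4-methyl-5-oxotetrahydrofuran-3-yl]-5-oxopyrrolidine-2-carboxylic acid | ClCCCCN1C(=O)[C@@H](C[C@H]1C(=O)O)[C@@H]1[C@@H](O[C@H]2C[C@@H](C)CC[C@@H]2C(C)C)OC(=O)[C@H]1C | intermediate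
13 | (R)-(3-methoxy-2-methyl-3-oxopropyl)zinc bromide | COC(=O)[C@@H](C)C[Zn]Br | starting material
14 | acid chloride of 12 | ClCCCCN1C(=O)[C@@H](C[C@H]1C(Cl)=O)[C@@H]1[C@@H](O[C@H]2C[C@@H](C)CC[C@@H]2C(C)C)OC(=O)[C@H]1C | intermediate
15 | γ-keto ester (C18 ketone, C20 S, C21 methyl ester) | ClCCCCN1C(=O)[C@@H](C[C@H]1C(=O)C[C@H](C)C(=O)OC)[C@@H]1[C@@H](O[C@H]2C[C@@H](C)CC[C@@H]2C(C)C)OC(=O)[C@H]1C | intermediate
16 | (18S)-γ-hydroxy ester | ClCCCCN1C(=O)[C@@H](C[C@H]1[C@@H](O)C[C@H](C)C(=O)OC)[C@@H]1[C@@H](O[C@H]2C[C@@H](C)CC[C@@H]2C(C)C)OC(=O)[C@H]1C | intermediate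
17 | bis-lactone acylal (ring D closed, menthyl acylal kept) | ClCCCCN1C(=O)[C@@H](C[C@H]1[C@@H]1C[C@H](C)C(=O)O1)[C@@H]1[C@@H](O[C@H]2C[C@@H](C)CC[C@@H]2C(C)C)OC(=O)[C@H]1C | intermediate
18 | lactol (pseudo-acid), both C11 epimers | ClCCCCN1C(=O)[C@@H](C[C@H]1[C@@H]1C[C@H](C)C(=O)O1)[C@@H]1C(O)OC(=O)[C@H]1C | intermediate
19 | aldehyde ester, methyl (2S,3S)-3-[(3S,5S)-1-(4-chlorobutyl)-5-[(2S,4S)-4-methyl-5-oxotetrahydrofuran-2-yl]-2-oxopyrrolidin-3-yl]-2-methyl-4-oxobutanoate | ClCCCCN1C(=O)[C@@H](C[C@H]1[C@@H]1C[C@H](C)C(=O)O1)[C@H](C=O)[C@H](C)C(=O)OC | intermediate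
20 | (S)-4-benzyloxazolidin-2-one | O=C1N[C@@H](Cc2ccccc2)CO1 | starting material
21 | butanoyl chloride | CCCC(Cl)=O | starting material
22 | N-lithio derivative of 20 | [Li]N1[C@@H](Cc2ccccc2)COC1=O | intermediate
23 | (S)-4-benzyl-3-butanoyloxazolidin-2-one | CCCC(=O)N1[C@@H](Cc2ccccc2)COC1=O | intermediate
24 | (Z)-dibutylboron enolate of 23 | CC/C=C(\OB(CCCC)CCCC)N1[C@@H](Cc2ccccc2)COC1=O | intermediate
25 | syn-aldol adduct (C10 S, C11 R, C14 methyl ester) | ClCCCCN1C(=O)[C@@H](C[C@H]1[C@@H]1C[C@H](C)C(=O)O1)[C@H]([C@@H](O)[C@H](CC)C(=O)N1[C@@H](Cc2ccccc2)COC1=O)[C@H](C)C(=O)OC | intermediate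
26 | imide lactone (rings B, C, D; C9 N-acyl oxazolidinone) | ClCCCCN1C(=O)[C@@H](C[C@H]1[C@@H]1C[C@H](C)C(=O)O1)[C@@H]1[C@H]([C@H](CC)C(=O)N2[C@@H](Cc3ccccc3)COC2=O)OC(=O)[C@H]1C | intermediate
27 | C9 peroxy acid | ClCCCCN1C(=O)[C@@H](C[C@H]1[C@@H]1C[C@H](C)C(=O)O1)[C@@H]1[C@H]([C@H](CC)C(=O)OO)OC(=O)[C@H]1C | intermediate
28 | chloro acid (C9 CO2H, C8 Cl) | ClCCCCN1C(=O)[C@@H](C[C@H]1[C@@H]1C[C@H](C)C(=O)O1)[C@@H]1[C@H]([C@H](CC)C(=O)O)OC(=O)[C@H]1C | intermediate
29 | iodo acid (C9 CO2H, C8 I) | ICCCCN1C(=O)[C@@H](C[C@H]1[C@@H]1C[C@H](C)C(=O)O1)[C@@H]1[C@H]([C@H](CC)C(=O)O)OC(=O)[C@H]1C | intermediate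
30 | S-(pyridin-2-yl) thioester of 29 | ICCCCN1C(=O)[C@@H](C[C@H]1[C@@H]1C[C@H](C)C(=O)O1)[C@@H]1[C@H]([C@H](CC)C(=O)Sc2ccccn2)OC(=O)[C@H]1C | intermediate
31 | target keto lactam | CC[C@@H]1C(=O)CCCCN2C(=O)[C@@H](C[C@H]2[C@@H]2C[C@H](C)C(=O)O2)[C@@H]2[C@H]1OC(=O)[C@H]2C | target

**Count**

Total steps: 14. Longest linear sequence: 13 (steps 1–8 and 10–14; step 9 is a one-step side branch).

**Steps most likely to fail**

Step 14 (Proposed new method). Intermolecular coupling and simple reduction of the C–I bond may outrun capture of the C8 radical by the acyl–nickel centre of the same molecule. The fallback closes the same bond at the aldehyde oxidation level with known chemistry. It sets out from iodo acid 29: BH3·THF at 0 °C should reduce only the carboxylic acid and give iodo alcohol F1; Dess–Martin periodinane gives iodo aldehyde F2; a SmI2/HMPA-promoted intramolecular Barbier reaction in THF at high dilution should close ring A as the C9 carbinol F3 (either C9 epimer serves); Dess–Martin oxidation of F3 comes back to the route at 31.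

Step 3. Proton transfer between the enolates and the butenolide, or poor pairing of the two chiral partners in the closed lithium transition state, may erode the one-pot addition/methylation. The fallback separates the two events and runs the addition through an open transition state. It sets out from 5: LiN(i-Pr)2 then Me3SiCl gives silyl ketene N,O-acetal F4; a Mukaiyama–Michael addition of F4 to 6 (TBSOTf cat., CH2Cl2, −78 °C, aqueous work-up) should give the unmethylated lactone F5; LiN(SiMe3)2 (1 equiv, which removes only the more acidic lactone α-proton) and MeI then methylate anti to the C12 substituent, and the route is rejoined at 9.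

Step 11. β-Elimination of the ring-C carboxylate from the enolisable imide, or attack of hydroperoxide and hydroxide at the ring carbonyls, may compete with cleavage of the auxiliary. The fallback reaches the acid without an auxiliary. It sets out from aldehyde 19: asymmetric (Z)-pent-2-enylboration with the diisopinocampheylborane reagent of the antipode that delivers the 11S carbinol (expected to be the one made from (+)-α-pinene) should give the syn homoallylic alcohol F6; PPTS closes ring C to vinyl lactone F7; ozonolysis (O3, then Me2S) gives aldehyde F8; Pinnick oxidation (NaClO2, NaH2PO4, 2-methylbut-2-ene) comes back to the route at 28.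

**Further compounds**

F1 | step 14 | iodo alcohol (C9 CH2OH) | ICCCCN1C(=O)[C@@H](C[C@H]1[C@@H]1C[C@H](C)C(=O)O1)[C@@H]1[C@H]([C@H](CC)CO)OC(=O)[C@H]1C
F2 | step 14 | iodo aldehyde (C9 CHO) | ICCCCN1C(=O)[C@@H](C[C@H]1[C@@H]1C[C@H](C)C(=O)O1)[C@@H]1[C@H]([C@H](CC)C=O)OC(=O)[C@H]1C
F3 | step 14 | ring-A C9 carbinol (both C9 epimers) | CC[C@@H]1C(O)CCCCN2C(=O)[C@@H](C[C@H]2[C@@H]2C[C@H](C)C(=O)O2)[C@@H]2[C@H]1OC(=O)[C@H]2C
F4 | step 3 | trimethylsilyl ketene N,O-acetal of 5 | C[Si](C)(C)OC1=CC[C@@H](CO[Si](C)(C)C(C)(C)C)N1CCCCCl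
F5 | step 3 | unmethylated Michael adduct (C13 H2) | ClCCCCN1C(=O)[C@@H](C[C@H]1CO[Si](C)(C)C(C)(C)C)[C@@H]1[C@@H](O[C@H]2C[C@@H](C)CC[C@@H]2C(C)C)OC(=O)C1
F6 | step 11 | syn homoallylic alcohol (C9 as vinyl CH, C14 methyl ester) | ClCCCCN1C(=O)[C@@H](C[C@H]1[C@@H]1C[C@H](C)C(=O)O1)[C@H]([C@@H](O)[C@H](CC)C=C)[C@H](C)C(=O)OC
F7 | step 11 | vinyl lactone (ring C closed, C9 as vinyl CH) | ClCCCCN1C(=O)[C@@H](C[C@H]1[C@@H]1C[C@H](C)C(=O)O1)[C@@H]1[C@H]([C@H](CC)C=C)OC(=O)[C@H]1C
F8 | step 11 | chloro aldehyde (C9 CHO) | ClCCCCN1C(=O)[C@@H](C[C@H]1[C@@H]1C[C@H](C)C(=O)O1)[C@@H]1[C@H]([C@H](CC)C=O)OC(=O)[C@H]1C
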